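**Retrosynthetic overview**

- The route rests on ring B of the bicyclo[3.3.1]nonane: C6H2 and C7H(prenyl) lie between bridgehead C5 and C8Me2 on bridgehead C1. Ring C1–C8–C7–C6–C5–C9 is therefore cut at C5–C6 and at C7–prenyl, back to a C1 1,1-dimethylallyl group (C8Me2–C7H=C6H2), a C5 radical of the C4/C9 dione, and a tert-prenyl sulfone.
- Ring A (C1–C2–C3–C4–C5–C9) is present from the start as cyclohexane-1,3-dione. Ring B is closed second, by the radical cascade, which also sets C5 and C7.
- The quaternary C1 comes from C-geranylation, O-prenylation and Claisen rearrangement, which give an achiral 2-geranyl-2-(dimethylallyl)-1,3-dione. A CBS desymmetrising reduction then fixes C1 and leaves C2 as CH(OMe).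
- The C4 carbonyl and the C5 geranyl group are added by desaturation, β-borylation/oxidation and C-alkylation. After the cascade the C2(OMe)=C3 enol ether is made by dehydrogenation.
- End game: C3 lithiation and aroylation with 3,4-bis(silyloxy)benzoyl chloride, desilylation, O-demethylation.

Key step: step 11

Numbering and abbreviations: C1–C9 are the atoms of the bicyclo[3.3.1]nonane core of the target; geranyl = (2E)-3,7-dimethylocta-2,6-dien-1-yl; prenyl = 3-methylbut-2-en-1-yl.

Remark: the cyclisation substrate is carried with C2 as CH(OMe) and C3 as CH2, because its fully unsaturated form, a 6-(1,1-dimethylallyl)cyclohexa-2,4-dienone, is the ortho-dienone of an aryl prenyl ether and should aromatise by retro-Claisen or Cope shift near room temperature.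

**Step 1**
Reactants: 1 cyclohexane-1,3-dione; 2 geranyl bromide
Product: 3 2-geranylcyclohexane-1,3-dione
Conditions: aq. KOH (1 M, 1.0 equiv), Bu4NI (5 mol %), 0 °C → rt
Reagents that add atoms: none
Why: C-alkylation of the cyclic 1,3-dione enolate by SN2 on the allylic bromide in aqueous base, where hydrogen bonding to the enolate oxygens favours attack through carbon and the E alkene is untouched.

**Step 2**
Reactants: 3 2-geranylcyclohexane-1,3-dione; 4 3-methylbut-2-en-1-ol
Product: 5 2-geranyl-3-(prenyloxy)cyclohex-2-en-1-one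
Conditions: PPh3, DIAD, THF, 0 °C → rt
Reagents that add atoms: none
Why: Mitsunobu O-alkylation of the acidic enol with the primary allylic alcohol gives the vinylogous ester and avoids the C-prenylation that competes with prenyl halides.

**Step 3**
Reactants: 5 2-geranyl-3-(prenyloxy)cyclohex-2-en-1-one
Product: 6 2-geranyl-2-(2-methylbut-3-en-2-yl)cyclohexane-1,3-dione
Conditions: o-xylene (degassed), BHT (cat.), 170 °C, sealed tube
Reagents that add atoms: none
Why: Thermal Claisen rearrangement ([3,3], chair transition state) delivers the CMe2 terminus of the prenyl ether to the geranyl-bearing carbon and so forms the quaternary carbon with its 1,1-dimethylallyl group; the product is achiral (mirror plane through that carbon).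

**Step 4**
Reactants: 6 2-geranyl-2-(2-methylbut-3-en-2-yl)cyclohexane-1,3-dione
Product: 7 (2R,3S)-2-geranyl-3-hydroxy-2-(2-methylbut-3-en-2-yl)cyclohexan-1-one
Conditions: (R)-Me-CBS (0.2 equiv), catecholborane (1.5 equiv), toluene, −78 → −40 °C
Reagents that add atoms: none
Why: Corey–Bakshi–Shibata reduction used as an enantiotopic-group-selective desymmetrisation: the (R)-oxazaborolidine delivers hydride to the carbonyl face on which O→quaternary carbon→CH2 runs clockwise, and for only one of the two carbonyls is this also the face anti to the axial geranyl group (dimethylallyl equatorial), so that carbonyl should be reduced, making the quaternary centre R and the carbinol S (OH cis to geranyl).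

**Step 5**
Reactants: 7 (2R,3S)-2-geranyl-3-hydroxy-2-(2-methylbut-3-en-2-yl)cyclohexan-1-one
Product: 8 (2R,3S)-2-geranyl-3-methoxy-2-(2-methylbut-3-en-2-yl)cyclohexan-1-one
Conditions: Me3OBF4, 1,8-bis(dimethylamino)naphthalene, CH2Cl2, 0 °C → rt
Reagents that add atoms: trimethyloxonium tetrafluoroborate, C[O+](C)C.F[B-](F)(F)F
Why: O-methylation of the secondary alcohol with Meerwein's salt and proton sponge under non-basic conditions, which avoids retro-aldol opening of the β-hydroxy ketone.

**Step 6**
Reactants: 8 (2R,3S)-2-geranyl-3-methoxy-2-(2-methylbut-3-en-2-yl)cyclohexan-1-one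
Product: 10 (5S,6R)-6-geranyl-5-methoxy-6-(2-methylbut-3-en-2-yl)cyclohex-2-en-1-one, via silyl enol ether 9 (not isolated)
Conditions: LDA, TMSCl, THF, −78 °C; then Pd(OAc)2 (1.05 equiv), MeCN, rt
Reagents that add atoms: none
Why: Saegusa–Ito dehydrogenation: the only enolisable position of the ketone (the CH2 opposite the quaternary carbon) is trapped as the silyl enol ether and Pd(II) then gives the enone by β-hydride elimination.

**Step 7**
Reactants: 10 (5S,6R)-6-geranyl-5-methoxy-6-(2-methylbut-3-en-2-yl)cyclohex-2-en-1-one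
Product: 12 (2R,3S)-2-geranyl-5-hydroxy-3-methoxy-2-(2-methylbut-3-en-2-yl)cyclohexan-1-one (C5 epimers), via boryl ketone 11 (not isolated)
Conditions: CuCl (5 mol %), Xantphos (5 mol %), NaOtBu (10 mol %), B2pin2 (1.1 equiv), MeOH (2 equiv), THF, rt; then NaBO3·4H2O, THF–H2O, rt
Reagents that add atoms: sodium perborate (tetrahydrate), [Na+].[Na+].O[B-]1(O)OO[B-](O)(O)OO1
Why: Copper-catalysed conjugate borylation of the enone followed by perborate oxidation of the C–B bond places oxygen on the β-carbon (future C4); the carbinol configuration does not matter because it is oxidised next.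

**Step 8**
Reactants: 12 (2R,3S)-2-geranyl-5-hydroxy-3-methoxy-2-(2-methylbut-3-en-2-yl)cyclohexan-1-one
Product: 13 (4R,5S)-4-geranyl-5-methoxy-4-(2-methylbut-3-en-2-yl)cyclohexane-1,3-dione
Conditions: TPAP (5 mol %), NMO (1.5 equiv), 4 Å MS, CH2Cl2, rt
Reagents that add atoms: none
Why: Ley–Griffith oxidation of the β-hydroxy ketone to the cyclic 1,3-dione, which leaves the alkenes and the methyl ether untouched.

**Step 9**
Reactants: 13 (4R,5S)-4-geranyl-5-methoxy-4-(2-methylbut-3-en-2-yl)cyclohexane-1,3-dione; 2 geranyl bromide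
Product: 14 (5S,6R)-2,6-digeranyl-3-hydroxy-5-methoxy-6-(2-methylbut-3-en-2-yl)cyclohex-2-en-1-one
Conditions: KOH (1.0 equiv), H2O–THF (1:1), 0 °C → rt
Reagents that add atoms: none
Why: C-alkylation of the 1,3-dione enolate at its central carbon (future C5) by SN2 on the allylic bromide, as in step 1; the product is kept at or below room temperature because its enol holds a 1,5-diene with the dimethylallyl group.

**Step 10**
Reactants: 15 allyl phenyl sulfone
Product: 17 3-methyl-3-(phenylsulfonyl)but-1-ene, via 3-(phenylsulfonyl)but-1-ene 16 (not isolated)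
Conditions: n-BuLi (1.05 equiv), THF, −78 °C, then MeI; second cycle of n-BuLi then MeI in the same flask
Reagents that add atoms: iodomethane, CI
Why: Two successive α-deprotonation/methylation cycles of the allylic sulfone; the sulfonyl-stabilised allyl anion alkylates at the α-carbon each time.

**Step 11**
Reactants: 14 (5S,6R)-2,6-digeranyl-3-hydroxy-5-methoxy-6-(2-methylbut-3-en-2-yl)cyclohex-2-en-1-one; 17 3-methyl-3-(phenylsulfonyl)but-1-ene
Product: 18 (1R,2S,5S,7R)-1,5-digeranyl-2-methoxy-8,8-dimethyl-7-prenylbicyclo[3.3.1]nonane-4,9-dione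
Conditions: [Ir(dF(CF3)ppy)2(dtbbpy)]PF6 (2 mol %), K2HPO4 (1.5 equiv), 17 (5 equiv), DMSO (0.05 M in 14), blue LEDs (450 nm), 15–20 °C, argon
Reagents that add atoms: none
Why: Proposed new method: the excited Ir(III) catalyst oxidises the potassium enolate of the C4/C9 dione to the C5 radical, which closes 6-endo-trig on C6 of the C1 dimethylallyl group (ring C1–C8–C7–C6–C5–C9); the secondary C7 radical adds to the CH2 terminus of 17 and β-scission releases the prenyl alkene and PhSO2•, which the reduced catalyst turns into sulfinate, so the step is redox-neutral. The closest known types are 1,3-dicarbonyl radicals (Mn(III) or photoredox) closing 6-endo on an α′-allyl group to give bicyclo[3.3.1]nonan-9-ones, and allylation of secondary alkyl radicals by allyl sulfones. C5 is fixed by the bridge: the C5–C6 bond can only form on the ring face that carries C8, so its configuration follows from C1. C7 is set by attack of the sulfone on the exo face, anti to the C2–C3–C4 bridge, whose endo C3–H screens the other face. The step needs 6-endo closure on the vinyl group in preference to 5-exo closure on the C1 geranyl alkene; the C9 carbonyl inside the forming ring, the open CH2 terminus next to the blocked neopentyl C7, and the strain of the alternative bicyclo[3.2.1] radical (expected to reopen) should secure it, and neither geranyl group can reach C7 from its equatorial bridgehead position.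

**Step 12**
Reactants: 18 (1R,2S,5S,7R)-1,5-digeranyl-2-methoxy-8,8-dimethyl-7-prenylbicyclo[3.3.1]nonane-4,9-dione
Product: 20 (1R,5S,7R)-1,5-digeranyl-2-methoxy-8,8-dimethyl-7-prenylbicyclo[3.3.1]non-2-ene-4,9-dione, via silyl enol ether 19 (not isolated)
Conditions: LDA, TMSCl, THF, −78 °C; then Pd(OAc)2 (1.1 equiv), MeCN, rt
Reagents that add atoms: none
Why: Saegusa–Ito dehydrogenation: the C4 ketone can enolise only towards C3 (C5 is quaternary, C9 has no α-hydrogen), the enolate is silylated in situ at −78 °C to forestall loss of methoxide, and Pd(II) removes the C2 hydrogen to give the β-methoxy enone, which erases the temporary C2 stereocentre.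

**Step 13**
Reactants: 21 3,4-dihydroxybenzoic acid
Product: 22 tert-butyldimethylsilyl 3,4-bis(tert-butyldimethylsilyloxy)benzoate
Conditions: TBSCl (3.5 equiv), imidazole, DMF, rt
Reagents that add atoms: tert-butyldimethylsilyl chloride, CC(C)(C)[Si](C)(C)Cl
Why: Silylation of both phenols and of the carboxylic acid (as silyl ester) with TBSCl/imidazole.

**Step 14**
Reactants: 22 tert-butyldimethylsilyl 3,4-bis(tert-butyldimethylsilyloxy)benzoate
Product: 23 3,4-bis(tert-butyldimethylsilyloxy)benzoyl chloride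
Conditions: (COCl)2, DMF (cat.), CH2Cl2, 0 °C → rt
Reagents that add atoms: oxalyl chloride, O=C(Cl)C(=O)Cl
Why: The silyl ester is converted directly into the acid chloride by oxalyl chloride/DMF (Vilsmeier-type activation under neutral conditions), with the aryl silyl ethers staying in place.

**Step 15**
Reactants: 20 (1R,5S,7R)-1,5-digeranyl-2-methoxy-8,8-dimethyl-7-prenylbicyclo[3.3.1]non-2-ene-4,9-dione; 23 3,4-bis(tert-butyldimethylsilyloxy)benzoyl chloride
Product: 25 3-[3,4-bis(tert-butyldimethylsilyloxy)benzoyl]-1,5-digeranyl-2-methoxy-8,8-dimethyl-7-prenylbicyclo[3.3.1]non-2-ene-4,9-dione (configuration as in 20), via C3-lithio vinylogous ester 24 (not isolated)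
Conditions: LiTMP (1.5 equiv), THF, −78 °C; then 23, −78 → −40 °C
Reagents that add atoms: none
Why: Deprotonation of the vinylogous ester at C3 by the hindered amide base (the vinyl anion is stabilised by the flanking carbonyl and the methoxy oxygen) and acylation of the vinyllithium by the aroyl chloride.

**Step 16**
Reactants: 25 3-[3,4-bis(tert-butyldimethylsilyloxy)benzoyl]-1,5-digeranyl-2-methoxy-8,8-dimethyl-7-prenylbicyclo[3.3.1]non-2-ene-4,9-dione
Product: 26 3-(3,4-dihydroxybenzoyl)-1,5-digeranyl-2-methoxy-8,8-dimethyl-7-prenylbicyclo[3.3.1]non-2-ene-4,9-dione (configuration as in 20)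
Conditions: HF·pyridine, pyridine, THF, 0 °C
Reagents that add atoms: none
Why: Fluoride cleavage of the two aryl silyl ethers under buffered conditions that touch neither the alkenes nor the vinylogous ester.

**Step 17**
Reactants: 26 3-(3,4-dihydroxybenzoyl)-1,5-digeranyl-2-methoxy-8,8-dimethyl-7-prenylbicyclo[3.3.1]non-2-ene-4,9-dione
Product: 27 CNP0178719.1, 3-(3,4-dihydroxybenzoyl)-1,5-digeranyl-4-hydroxy-8,8-dimethyl-7-prenylbicyclo[3.3.1]non-3-ene-2,9-dione (configuration as in 20)
Conditions: LiCl, DMSO (degassed), 120 °C, argon; dilute HCl work-up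
Reagents that add atoms: none
Why: Nucleophilic O-demethylation (Krapcho-type SN2 of chloride on the methyl group of the vinylogous ester) releases the enolised 2,4,9-trione without touching a stereocentre.

**Compound list**

1 | cyclohexane-1,3-dione | O=C1CCCC(=O)C1 | starting material
2 | geranyl bromide, (2E)-1-bromo-3,7-dimethylocta-2,6-diene | CC(C)=CCC/C(C)=C/CBr | starting material
3 | 2-geranylcyclohexane-1,3-dione (enol form) | CC(C)=CCC/C(C)=C/CC1=C(O)CCCC1=O | intermediate
4 | 3-methylbut-2-en-1-ol | CC(C)=CCO | starting material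
5 | 2-geranyl-3-(prenyloxy)cyclohex-2-en-1-one | CC(C)=CCC/C(C)=C/CC1=C(OCC=C(C)C)CCCC1=O | intermediate
6 | 2-geranyl-2-(2-methylbut-3-en-2-yl)cyclohexane-1,3-dione (achiral) | CC(C)=CCC/C(C)=C/CC1(C(C)(C)C=C)C(=O)CCCC1=O | intermediate
7 | (2R,3S)-2-geranyl-3-hydroxy-2-(2-methylbut-3-en-2-yl)cyclohexan-1-one (OH cis to geranyl) | C=CC(C)(C)[C@@]1(C/C=C(\C)CCC=C(C)C)C(=O)CCC[C@@H]1O | intermediate
8 | (2R,3S)-2-geranyl-3-methoxy-2-(2-methylbut-3-en-2-yl)cyclohexan-1-one | C=CC(C)(C)[C@@]1(C/C=C(\C)CCC=C(C)C)C(=O)CCC[C@@H]1OC | intermediate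
9 | [(5S,6R)-6-geranyl-5-methoxy-6-(2-methylbut-3-en-2-yl)cyclohex-1-en-1-yl]oxytrimethylsilane | C=CC(C)(C)[C@@]1(C/C=C(\C)CCC=C(C)C)C(O[Si](C)(C)C)=CCC[C@@H]1OC | intermediate (not isolated)
10 | (5S,6R)-6-geranyl-5-methoxy-6-(2-methylbut-3-en-2-yl)cyclohex-2-en-1-one | C=CC(C)(C)[C@@]1(C/C=C(\C)CCC=C(C)C)C(=O)C=CC[C@@H]1OC | intermediate
11 | (2R,3S)-2-geranyl-3-methoxy-2-(2-methylbut-3-en-2-yl)-5-(4,4,5,5-tetramethyl-1,3,2-dioxaborolan-2-yl)cyclohexan-1-one (C5 epimers) | C=CC(C)(C)[C@@]1(C/C=C(\C)CCC=C(C)C)C(=O)CC(B2OC(C)(C)C(C)(C)O2)C[C@@H]1OC | intermediate (not isolated)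
12 | (2R,3S)-2-geranyl-5-hydroxy-3-methoxy-2-(2-methylbut-3-en-2-yl)cyclohexan-1-one (C5 epimers) | C=CC(C)(C)[C@@]1(C/C=C(\C)CCC=C(C)C)C(=O)CC(O)C[C@@H]1OC | intermediate
13 | (4R,5S)-4-geranyl-5-methoxy-4-(2-methylbut-3-en-2-yl)cyclohexane-1,3-dione | C=CC(C)(C)[C@@]1(C/C=C(\C)CCC=C(C)C)C(=O)CC(=O)C[C@@H]1OC | intermediate
14 | (5S,6R)-2,6-digeranyl-3-hydroxy-5-methoxy-6-(2-methylbut-3-en-2-yl)cyclohex-2-en-1-one (enol form of the 2,4-digeranyl-1,3-dione; cyclisation precursor) | CC(C)=CCC/C(C)=C/CC1=C(O)C[C@H](OC)[C@@](C/C=C(\C)CCC=C(C)C)(C(C)(C)C=C)C1=O | intermediate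
15 | allyl phenyl sulfone | C=CCS(=O)(=O)c1ccccc1 | starting material
16 | 3-(phenylsulfonyl)but-1-ene (racemic) | C=CC(C)S(=O)(=O)c1ccccc1 | intermediate (not isolated)
17 | 3-methyl-3-(phenylsulfonyl)but-1-ene | C=CC(C)(C)S(=O)(=O)c1ccccc1 | intermediate
18 | (1R,2S,5S,7R)-1,5-digeranyl-2-methoxy-8,8-dimethyl-7-prenylbicyclo[3.3.1]nonane-4,9-dione (7-prenyl exo, 2-OMe trans to C8) | CC(C)=CCC/C(C)=C/C[C@]12C[C@@H](CC=C(C)C)C(C)(C)[C@](C/C=C(\C)CCC=C(C)C)([C@@H](OC)CC1=O)C2=O | intermediate
19 | 4-trimethylsilyloxy-3-ene derivative of 18 (C3=C4 silyl enol ether) | CC(C)=CCC/C(C)=C/C[C@]12C[C@@H](CC=C(C)C)C(C)(C)[C@](C/C=C(\C)CCC=C(C)C)([C@@H](OC)C=C1O[Si](C)(C)C)C2=O | intermediate (not isolated)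
20 | (1R,5S,7R)-1,5-digeranyl-2-methoxy-8,8-dimethyl-7-prenylbicyclo[3.3.1]non-2-ene-4,9-dione | CC(C)=CCC/C(C)=C/C[C@]12C[C@@H](CC=C(C)C)C(C)(C)[C@](C/C=C(\C)CCC=C(C)C)(C(OC)=CC1=O)C2=O | intermediate
21 | 3,4-dihydroxybenzoic acid | OC(=O)c1ccc(O)c(O)c1 | starting material
22 | tert-butyldimethylsilyl 3,4-bis(tert-butyldimethylsilyloxy)benzoate | CC(C)(C)[Si](C)(C)OC(=O)c1ccc(O[Si](C)(C)C(C)(C)C)c(O[Si](C)(C)C(C)(C)C)c1 | intermediate
23 | 3,4-bis(tert-butyldimethylsilyloxy)benzoyl chloride | O=C(Cl)c1ccc(O[Si](C)(C)C(C)(C)C)c(O[Si](C)(C)C(C)(C)C)c1 | intermediate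
24 | 3-lithio derivative of 20 | CC(C)=CCC/C(C)=C/C[C@]12C[C@@H](CC=C(C)C)C(C)(C)[C@](C/C=C(\C)CCC=C(C)C)(C(OC)=C([Li])C1=O)C2=O | intermediate (not isolated)
25 | 3-[3,4-bis(tert-butyldimethylsilyloxy)benzoyl] derivative of 20 | CC(C)=CCC/C(C)=C/C[C@]12C[C@@H](CC=C(C)C)C(C)(C)[C@](C/C=C(\C)CCC=C(C)C)(C(OC)=C(C(=O)c3ccc(O[Si](C)(C)C(C)(C)C)c(O[Si](C)(C)C(C)(C)C)c3)C1=O)C2=O | intermediate
26 | 3-(3,4-dihydroxybenzoyl) derivative of 20 | CC(C)=CCC/C(C)=C/C[C@]12C[C@@H](CC=C(C)C)C(C)(C)[C@](C/C=C(\C)CCC=C(C)C)(C(OC)=C(C(=O)c3ccc(O)c(O)c3)C1=O)C2=O | intermediate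
27 | CNP0178719.1 | CC(C)=CCC/C(C)=C/C[C@]12C[C@@H](CC=C(C)C)C(C)(C)[C@](C/C=C(\C)CCC=C(C)C)(C(=O)C(C(=O)c3ccc(O)c(O)c3)=C1O)C2=O | target

**Step count**

Total: 17 steps. Longest linear sequence: 14 steps (steps 1–9, 11, 12, 15, 16, 17).

**Steps most likely to fail, with fallbacks**

Step 11 (proposed new method). Three things may go wrong:
- the C5 radical may close 5-exo on the C1 geranyl alkene instead of 6-endo on the vinyl group;
- the sulfone may allylate the C5 radical before ring closure;
- reversible addition of the sulfonyl radical may scramble the E geranyl alkenes.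

The fallback makes the two bonds in separate, known operations and sets out from 14. Bromination at C5 with NBS (CH2Cl2, 0 °C) should give (4R,5S)-2-bromo-2,4-digeranyl-5-methoxy-4-(2-methylbut-3-en-2-yl)cyclohexane-1,3-dione F1. A bromine-atom-transfer radical cyclisation of this α-bromo-1,3-dione (Et3B/air, Yb(OTf)3, CH2Cl2, −78 °C) closes ring B 6-endo and leaves bromine on C7, giving 7-bromo-1,5-digeranyl-2-methoxy-8,8-dimethylbicyclo[3.3.1]nonane-4,9-dione F2. Radical allylation of this secondary bromide with sulfone 17 (hexabutylditin, hν, benzene) then places the prenyl group on the exo face and returns to the route at 18.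

Step 3. The Claisen rearrangement has to join two fully substituted carbons; at the temperature it needs, the prenyl ether may instead lose isoprene or undergo a [1,3] shift to the linear prenyl isomer. The fallback reverses the order in which the two C1 substituents are introduced and sets out from 1. Mitsunobu etherification of 1 with 4 gives 3-(prenyloxy)cyclohex-2-en-1-one F3. Its Claisen rearrangement onto the unsubstituted enol carbon is much easier (toluene, 110–140 °C) and gives 2-(2-methylbut-3-en-2-yl)cyclohexane-1,3-dione F4. Palladium-catalysed allylic alkylation of F4 with geranyl acetate (Pd(PPh3)4, DBU, THF), in which any O-geranyl ether re-ionises and is funnelled to carbon, then gives 6, where the route is rejoined.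

Step 4. The desymmetrisation may discriminate poorly between the two carbonyls, because it depends on the facial bias of a very hindered diketone; if that bias ran the other way, the enantiomeric catalyst would be needed. The fallback sets C1 by resolution instead and sets out from 6. NaBH4 (MeOH, −20 °C) should reduce one carbonyl from the face anti to the axial geranyl group and give the racemic hydroxy ketone, that is 7 together with its enantiomer (2S,3R)-2-geranyl-3-hydroxy-2-(2-methylbut-3-en-2-yl)cyclohexan-1-one F5. Esterification with (S)-O-methylmandelic acid (DCC, DMAP) gives the diastereomeric esters, the (S)-O-methylmandelate of 7 F6 and the (S)-O-methylmandelate of the enantiomer F7, which are separated by chromatography. Hydrolysis of F6 (LiOH, THF–H2O, 0 °C) returns 7.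

**Further compounds**

F1 | step 11 | (4R,5S)-2-bromo-2,4-digeranyl-5-methoxy-4-(2-methylbut-3-en-2-yl)cyclohexane-1,3-dione (C2 epimers) | CC(C)=CCC/C(C)=C/CC1(Br)C(=O)C[C@H](OC)[C@@](C/C=C(\C)CCC=C(C)C)(C(C)(C)C=C)C1=O
F2 | step 11 | 7-bromo-1,5-digeranyl-2-methoxy-8,8-dimethylbicyclo[3.3.1]nonane-4,9-dione (C7 epimers, other centres as in 18) | CC(C)=CCC/C(C)=C/C[C@]12CC(Br)C(C)(C)[C@](C/C=C(\C)CCC=C(C)C)([C@@H](OC)CC1=O)C2=O
F3 | step 3 | 3-(prenyloxy)cyclohex-2-en-1-one | CC(C)=CCOC1=CC(=O)CCC1
F4 | step 3 | 2-(2-methylbut-3-en-2-yl)cyclohexane-1,3-dione (enol form) | C=CC(C)(C)C1=C(O)CCCC1=O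
F5 | step 4 | (2S,3R)-2-geranyl-3-hydroxy-2-(2-methylbut-3-en-2-yl)cyclohexan-1-one | C=CC(C)(C)[C@]1(C/C=C(\C)CCC=C(C)C)C(=O)CCC[C@H]1O
F6 | step 4 | (1S,2R)-2-geranyl-2-(2-methylbut-3-en-2-yl)-3-oxocyclohexyl (S)-2-methoxy-2-phenylacetate | C=CC(C)(C)[C@@]1(C/C=C(\C)CCC=C(C)C)C(=O)CCC[C@@H]1OC(=O)[C@@H](OC)c2ccccc2
F7 | step 4 | (1R,2S)-2-geranyl-2-(2-methylbut-3-en-2-yl)-3-oxocyclohexyl (S)-2-methoxy-2-phenylacetate | C=CC(C)(C)[C@]1(C/C=C(\C)CCC=C(C)C)C(=O)CCC[C@H]1OC(=O)[C@@H](OC)c2ccccc2
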